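**Plan**

- The target is an achiral diaryl ether. Ring A carries C1 CH2OH, C2 Br, C3 O-aryl, C4 OH, C5 Br, C6 H; ring B carries C1' ether carbon, C2' CH2OH, C4' Br, C5' and C6' OH.
- The two CH2OH groups are traced back to a C1 methyl ester and a C2' aldehyde. The C5–Br and C4'–Br bonds are cut as late phenol-directed brominations, and C2–Br as an ester-directed magnesiation/bromination.
- Ring A is cut at C3–C4 and C4–C5. The phenolic carbon C4 lies between the ether-bearing C3 and C5, so it can be carbon monoxide inserted between the ends of the chain C5–C6–C1–C2–C3, which already holds ring B on the C3 oxygen and the ester on C1.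
- That dienyl acetate is cut at C1–C2 (Suzuki–Miyaura coupling) into an (E)-2-aryloxyvinylboronate and a (Z)-2-iodo-4-hydroxybutenoate; the O–C3 bond goes back to the ring B phenol and trichloroethylene.
- Forward: ring B is purchased; O-vinylation, alkyne formation and hydroboration, coupling and acetylation, carbonylative closure of ring A, then bromine installation and reduction.
- No stereocentre is present. The alkene geometries of the precursor come from syn hydroboration (E enol ether) and trans hydroalumination/iodination (Z iodide, which places C5 and C2 cis on C6=C1).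

Key step: step 8

Remark on the chemistry: the ring B aldehyde is carried as a 1,3-dioxolane rather than an acyclic acetal, because the cyclic acetal should better survive chromatography and the hot Ac2O/NEt3 medium of the ring closure.

**Route**

Step 1
Reactants: 1 2-hydroxy-3,4-dimethoxybenzaldehyde; 2 trichloroethylene
Product: 4 2-[(E)-1,2-dichloroethenyloxy]-3,4-dimethoxybenzaldehyde, via dichloroacetylene 3 (not isolated)
Conditions: K2CO3, DMF, 70 °C
Reagents that add atoms: none
Why: Carbonate-induced loss of HCl from trichloroethylene gives dichloroacetylene, to which the phenoxide adds with anti protonation; this is the established O-(1,2-dichlorovinylation) of phenols, which tolerates the aldehyde and should give the E isomer.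

Step 2
Reactants: 4 2-[(E)-1,2-dichloroethenyloxy]-3,4-dimethoxybenzaldehyde
Product: 5 2-{2-[(E)-1,2-dichloroethenyloxy]-3,4-dimethoxyphenyl}-1,3-dioxolane
Conditions: HOCH2CH2OH, HC(OEt)3, pTsOH·H2O (cat.), CH2Cl2, rt
Reagents that add atoms: ethylene glycol, OCCO
Why: Acid-catalysed acetalization with orthoformate as water scavenger masks the aldehyde against n-BuLi and the later amide base, and the electron-poor dichlorovinyl ether should not be protonated under these mild conditions.

Step 3
Reactants: 5 2-{2-[(E)-1,2-dichloroethenyloxy]-3,4-dimethoxyphenyl}-1,3-dioxolane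
Product: 8 2-[2-(ethynyloxy)-3,4-dimethoxyphenyl]-1,3-dioxolane, via chloroethynyl ether 6 (not isolated), via lithium acetylide 7 (not isolated)
Conditions: n-BuLi (2.5 equiv), Et2O, −78 → −40 °C; then H2O, −78 °C
Reagents that add atoms: none
Why: Vinylic deprotonation and loss of LiCl give the chloroalkyne, chlorine–lithium exchange gives the acetylide and water protonates it, which is the standard dichlorovinyl ether route to aryl ethynyl ethers; the two ortho substituents shield the sensitive ynol ether, which is used at once.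

Step 4
Reactants: 8 2-[2-(ethynyloxy)-3,4-dimethoxyphenyl]-1,3-dioxolane
Product: 9 2-{(E)-2-[6-(1,3-dioxolan-2-yl)-2,3-dimethoxyphenoxy]ethenyl}-4,4,5,5-tetramethyl-1,3,2-dioxaborolane
Conditions: HBpin, Cp2ZrHCl (10 mol %), NEt3 (10 mol %), CH2Cl2, rt
Reagents that add atoms: pinacolborane, CC1(C)OBOC1(C)C
Why: Zirconocene-hydride-catalysed hydroboration of a terminal alkynyl ether is a syn addition that places boron on the terminal carbon, so the E-configured 2-aryloxyvinylboronate (the future C2=C3 unit) should result.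

Step 5
Reactants: 10 methyl 4-hydroxybut-2-ynoate
Product: 12 methyl (Z)-4-hydroxy-2-iodobut-2-enoate, via cyclic alkenylaluminate 11 (not isolated)
Conditions: NaAlH2(OCH2CH2OMe)2, THF, −72 °C; then N-iodosuccinimide, THF, −72 → −20 °C
Reagents that add atoms: N-iodosuccinimide, O=C1CCC(=O)N1I
Why: The alkoxide-bound aluminium hydride delivers hydride to the β-carbon in a trans hydroalumination of the γ-hydroxy ynoate, and iodinolysis of the C–Al bond with retention places iodine cis to CH2OH (Z), the geometry that later holds C5 and C2 cis.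

Step 6
Reactants: 9 2-{(E)-2-[6-(1,3-dioxolan-2-yl)-2,3-dimethoxyphenoxy]ethenyl}-4,4,5,5-tetramethyl-1,3,2-dioxaborolane; 12 methyl (Z)-4-hydroxy-2-iodobut-2-enoate
Product: 13 methyl (2E,3E)-4-[6-(1,3-dioxolan-2-yl)-2,3-dimethoxyphenoxy]-2-(2-hydroxyethylidene)but-3-enoate
Conditions: Pd(PPh3)4 (5 mol %), K3PO4, THF/H2O, 45 °C
Reagents that add atoms: none
Why: Suzuki–Miyaura coupling of an α-iodoenoate with an alkenylboronate forms the C1–C2 bond with retention at both alkenes, and the free allylic alcohol, unlike an allylic acetate, is not ionized by zerovalent palladium.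

Step 7
Reactants: 13 methyl (2E,3E)-4-[6-(1,3-dioxolan-2-yl)-2,3-dimethoxyphenoxy]-2-(2-hydroxyethylidene)but-3-enoate
Product: 14 methyl (2E,3E)-2-(2-acetoxyethylidene)-4-[6-(1,3-dioxolan-2-yl)-2,3-dimethoxyphenoxy]but-3-enoate
Conditions: Ac2O, pyridine, DMAP (cat.), CH2Cl2, 0 °C
Reagents that add atoms: acetic anhydride, CC(=O)OC(C)=O
Why: Standard DMAP-catalysed O-acetylation of the primary allylic alcohol installs the leaving group for the carbonylation without touching the aryl dienyl ether or the dioxolane.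

Step 8
Reactants: 14 methyl (2E,3E)-2-(2-acetoxyethylidene)-4-[6-(1,3-dioxolan-2-yl)-2,3-dimethoxyphenoxy]but-3-enoate; 15 carbon monoxide
Product: 19 methyl 4-acetoxy-3-[6-(1,3-dioxolan-2-yl)-2,3-dimethoxyphenoxy]benzoate, via dienylketene 16 (not isolated), via cyclohexadienone 17 (not isolated), via phenol 18 (not isolated)
Conditions: PdCl2(PPh3)2 (5 mol %), CO (60 atm), Ac2O (2 equiv), NEt3 (2 equiv), toluene, 140 °C
Reagents that add atoms: acetic anhydride, CC(=O)OC(C)=O
Why: Zerovalent palladium, formed from the divalent palladium precatalyst under CO and NEt3, ionizes the allylic acetate to an η3-pentadienylpalladium complex, CO inserts at the primary terminus C5 (bond C4–C5) and NEt3 converts the 3,5-dienoyl species into dienylketene 16. Thermal disrotatory 6π-electrocyclization then joins the ketene carbon C4 to the aryloxy-bearing terminus C3 (bond C3–C4), closing the six-membered ring A as dienone 17, which enolizes to phenol 18 and is acetylated by Ac2O. The closest known reaction is the palladium-catalysed cyclocarbonylation of 2,4-pentadienyl acetates to phenyl acetates. No stereocentre survives, because the sp3 carbon C3 of 17 is lost on aromatization. The step needs CO insertion at the unsubstituted allyl terminus and a cis relation of C5 and C2 across C6=C1; the first is favoured because the CH2 end is the least hindered terminus and the chain offers no β-hydrogen for diene formation, the second is built into 14 and can also be reached by syn/anti equilibration of the allyl complex. Because the aryloxy group sits on the far terminus C3, it ends ortho to the new oxygen and meta to the ester, as ring A requires.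

Step 9
Reactants: 19 methyl 4-acetoxy-3-[6-(1,3-dioxolan-2-yl)-2,3-dimethoxyphenoxy]benzoate
Product: 21 methyl 3-[6-(1,3-dioxolan-2-yl)-2,3-dimethoxyphenoxy]-4-methoxybenzoate, via potassium phenoxide 20 (not isolated)
Conditions: K2CO3 (2 equiv), MeOH, rt; evaporate; then MeI, DMF, rt
Reagents that add atoms: iodomethane, IC
Why: Carbonate-mediated methanolysis of the aryl acetate leaves the potassium phenoxide 20, which is O-methylated in the same flask in a Williamson etherification, exchanging the base-labile acetate for an ether that withstands the amide base.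

Step 10
Reactants: 21 methyl 3-[6-(1,3-dioxolan-2-yl)-2,3-dimethoxyphenoxy]-4-methoxybenzoate
Product: 23 methyl 2-bromo-3-[6-(1,3-dioxolan-2-yl)-2,3-dimethoxyphenoxy]-4-methoxybenzoate, via arylmagnesium chloride 22 (not isolated)
Conditions: TMPMgCl·LiCl (1.5 equiv), THF, 0 °C; then BrCCl2CCl2Br, −40 °C → rt
Reagents that add atoms: 1,2-dibromo-1,1,2,2-tetrachloroethane, BrC(Cl)(Cl)C(Cl)(Cl)Br
Why: Directed ortho-magnesiation of a benzoate with TMPMgCl·LiCl should occur at C2, the position acidified and chelated by both the ester and the aryloxy oxygen, and the arylmagnesium is then brominated by the positive-bromine donor.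

Step 11
Reactants: 23 methyl 2-bromo-3-[6-(1,3-dioxolan-2-yl)-2,3-dimethoxyphenoxy]-4-methoxybenzoate
Product: 24 methyl 2-bromo-3-(6-formyl-2,3-dihydroxyphenoxy)-4-hydroxybenzoate
Conditions: BBr3 (8 equiv), CH2Cl2, −78 → 0 °C; then H2O
Reagents that add atoms: water, O
Why: BBr3 demethylation of the three aryl methyl ethers proceeds at low temperature, where a methyl benzoate and the diaryl ether persist, and the same Lewis acid opens the dioxolane so that aqueous work-up returns the aldehyde.

Step 12
Reactants: 24 methyl 2-bromo-3-(6-formyl-2,3-dihydroxyphenoxy)-4-hydroxybenzoate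
Product: 25 methyl 2,5-dibromo-3-(4-bromo-6-formyl-2,3-dihydroxyphenoxy)-4-hydroxybenzoate
Conditions: Br2 (2.05 equiv), AcOH, rt
Reagents that add atoms: bromine, BrBr
Why: Electrophilic aromatic bromination is steered by the free hydroxyls: on ring A only C5 is ortho to the C4 hydroxyl (the para position is blocked by the ester), and on ring B C4' is ortho to the C5' hydroxyl and para to the ether oxygen, whereas C3' is para to only one hydroxyl and ortho to the formyl group.

Step 13
Reactants: 25 methyl 2,5-dibromo-3-(4-bromo-6-formyl-2,3-dihydroxyphenoxy)-4-hydroxybenzoate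
Product: 26 2,5-dibromo-3-[4-bromo-2,3-dihydroxy-6-(hydroxymethyl)phenoxy]-4-hydroxybenzyl alcohol (CNP0104332.0)
Conditions: i-Bu2AlH (10 equiv), THF, −78 → 0 °C; aq. potassium sodium tartrate
Reagents that add atoms: none
Why: Excess i-Bu2AlH first converts the three phenols into aluminium phenoxides and then reduces both the methyl ester and the aldehyde to primary alcohols (hydride reduction), aryl bromides being inert to this reagent, and the neutral tartrate work-up avoids acid-induced quinone methide formation from the p-hydroxybenzyl alcohols.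

**Compound list**

1 | 2-hydroxy-3,4-dimethoxybenzaldehyde | O=Cc1ccc(OC)c(OC)c1O | starting material
2 | trichloroethylene | ClC=C(Cl)Cl | starting material
3 | dichloroacetylene (formed in situ) | ClC#CCl | intermediate
4 | 2-[(E)-1,2-dichloroethenyloxy]-3,4-dimethoxybenzaldehyde | O=Cc1ccc(OC)c(OC)c1O/C(Cl)=C\Cl | intermediate
5 | 2-{2-[(E)-1,2-dichloroethenyloxy]-3,4-dimethoxyphenyl}-1,3-dioxolane | COc1ccc(C2OCCO2)c(O/C(Cl)=C\Cl)c1OC | intermediate
6 | 2-{2-[(chloroethynyl)oxy]-3,4-dimethoxyphenyl}-1,3-dioxolane (formed in situ) | COc1ccc(C2OCCO2)c(OC#CCl)c1OC | intermediate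
7 | lithium [6-(1,3-dioxolan-2-yl)-2,3-dimethoxyphenoxy]ethynide (formed in situ) | COc1ccc(C2OCCO2)c(OC#C[Li])c1OC | intermediate
8 | 2-[2-(ethynyloxy)-3,4-dimethoxyphenyl]-1,3-dioxolane | COc1ccc(C2OCCO2)c(OC#C)c1OC | intermediate
9 | 2-{(E)-2-[6-(1,3-dioxolan-2-yl)-2,3-dimethoxyphenoxy]ethenyl}-4,4,5,5-tetramethyl-1,3,2-dioxaborolane | COc1ccc(C2OCCO2)c(O/C=C/B2OC(C)(C)C(C)(C)O2)c1OC | intermediate
10 | methyl 4-hydroxybut-2-ynoate | OCC#CC(=O)OC | starting material
11 | sodium 2,2-bis(2-methoxyethoxy)-3-(methoxycarbonyl)-2,5-dihydro-1,2-oxaluminol-2-uide, the alkoxide-chelated alkenylaluminate (formed in situ) | COC(=O)C1=CCO[Al-]1(OCCOC)OCCOC.[Na+] | intermediate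
12 | methyl (Z)-4-hydroxy-2-iodobut-2-enoate | OC/C=C(\I)C(=O)OC | intermediate
13 | methyl (2E,3E)-4-[6-(1,3-dioxolan-2-yl)-2,3-dimethoxyphenoxy]-2-(2-hydroxyethylidene)but-3-enoate | OC/C=C(\C=C\Oc1c(C2OCCO2)ccc(OC)c1OC)C(=O)OC | intermediate
14 | methyl (2E,3E)-2-(2-acetoxyethylidene)-4-[6-(1,3-dioxolan-2-yl)-2,3-dimethoxyphenoxy]but-3-enoate | CC(=O)OC/C=C(\C=C\Oc1c(C2OCCO2)ccc(OC)c1OC)C(=O)OC | intermediate
15 | carbon monoxide | [C-]#[O+] | starting material
16 | methyl (2E,3E)-4-[6-(1,3-dioxolan-2-yl)-2,3-dimethoxyphenoxy]-2-(3-oxoprop-2-en-1-ylidene)but-3-enoate, the dienylketene (formed in situ) | O=C=C/C=C(\C=C\Oc1c(C2OCCO2)ccc(OC)c1OC)C(=O)OC | intermediate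
17 | methyl 3-[6-(1,3-dioxolan-2-yl)-2,3-dimethoxyphenoxy]-4-oxocyclohexa-1,5-diene-1-carboxylate, racemic (formed in situ) | COC(=O)C1=CC(Oc2c(C3OCCO3)ccc(OC)c2OC)C(=O)C=C1 | intermediate
18 | methyl 3-[6-(1,3-dioxolan-2-yl)-2,3-dimethoxyphenoxy]-4-hydroxybenzoate (formed in situ) | COC(=O)c1ccc(O)c(Oc2c(C3OCCO3)ccc(OC)c2OC)c1 | intermediate
19 | methyl 4-acetoxy-3-[6-(1,3-dioxolan-2-yl)-2,3-dimethoxyphenoxy]benzoate | COC(=O)c1ccc(OC(C)=O)c(Oc2c(C3OCCO3)ccc(OC)c2OC)c1 | intermediate
20 | potassium 2-[6-(1,3-dioxolan-2-yl)-2,3-dimethoxyphenoxy]-4-(methoxycarbonyl)phenolate (formed in situ) | COC(=O)c1ccc([O-])c(Oc2c(C3OCCO3)ccc(OC)c2OC)c1.[K+] | intermediate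
21 | methyl 3-[6-(1,3-dioxolan-2-yl)-2,3-dimethoxyphenoxy]-4-methoxybenzoate | COC(=O)c1ccc(OC)c(Oc2c(C3OCCO3)ccc(OC)c2OC)c1 | intermediate
22 | chlorido{2-[6-(1,3-dioxolan-2-yl)-2,3-dimethoxyphenoxy]-3-methoxy-6-(methoxycarbonyl)phenyl}magnesium (formed in situ) | COC(=O)c1ccc(OC)c(Oc2c(C3OCCO3)ccc(OC)c2OC)c1[Mg]Cl | intermediate
23 | methyl 2-bromo-3-[6-(1,3-dioxolan-2-yl)-2,3-dimethoxyphenoxy]-4-methoxybenzoate | COC(=O)c1ccc(OC)c(Oc2c(C3OCCO3)ccc(OC)c2OC)c1Br | intermediate
24 | methyl 2-bromo-3-(6-formyl-2,3-dihydroxyphenoxy)-4-hydroxybenzoate | COC(=O)c1ccc(O)c(Oc2c(C=O)ccc(O)c2O)c1Br | intermediate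
25 | methyl 2,5-dibromo-3-(4-bromo-6-formyl-2,3-dihydroxyphenoxy)-4-hydroxybenzoate | COC(=O)c1cc(Br)c(O)c(Oc2c(C=O)cc(Br)c(O)c2O)c1Br | intermediate
26 | 2,5-dibromo-3-[4-bromo-2,3-dihydroxy-6-(hydroxymethyl)phenoxy]-4-hydroxybenzyl alcohol | OCc1cc(Br)c(O)c(Oc2c(CO)cc(Br)c(O)c2O)c1Br | target

**Step count and risks**

Total: 13 steps. Longest linear sequence: 12 steps (steps 1–4 and 6–13, from compound 1).

Steps most likely to fail:

1. Step 8. The electron-rich aryl dienyl ether may decompose or the catalyst may be deactivated at 140 °C before CO uptake and ketene formation occur. The fallback separates carbonylation from ring closure and keeps the same two bonds. It sets out from 13: ClCO2Et and pyridine (CH2Cl2, 0 °C) give methyl (2E,3E)-4-[6-(1,3-dioxolan-2-yl)-2,3-dimethoxyphenoxy]-2-[2-(ethoxycarbonyloxy)ethylidene]but-3-enoate F1. Decarboxylative alkoxycarbonylation of this allylic carbonate (Pd(OAc)2, PPh3, CO 20 atm, THF, 50 °C) forms the C4–C5 bond and gives methyl (2E,3E)-4-[6-(1,3-dioxolan-2-yl)-2,3-dimethoxyphenoxy]-2-(3-ethoxy-3-oxopropylidene)but-3-enoate F2. Selective saponification of the unconjugated ethyl ester (LiOH, 1 equiv, THF/H2O, 0 °C) gives (3E,5E)-6-[6-(1,3-dioxolan-2-yl)-2,3-dimethoxyphenoxy]-4-(methoxycarbonyl)hexa-3,5-dienoic acid F3. Heating F3 with Ac2O and NaOAc at 110 °C forms the mixed anhydride and from it dienylketene 16, which closes the C3–C4 bond as in the classical cyclization of 3,5-dienoic acids to aryl acetates. The route is rejoined at 19.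

2. Step 10. Metalation may occur at C6 instead of the crowded C2, or the arylmagnesium may add to a methyl ester. The fallback changes the directing group to a carboxylate and sets out from 21: LiOH (THF/MeOH/H2O, then NaH2PO4 buffer to spare the dioxolane) gives 3-[6-(1,3-dioxolan-2-yl)-2,3-dimethoxyphenoxy]-4-methoxybenzoic acid F4. Treatment with LiTMP (3 equiv, THF, 0 °C) lithiates between the carboxylate and the aryloxy group, the known preference of 3-alkoxybenzoic acids, and BrCCl2CCl2Br gives 2-bromo-3-[6-(1,3-dioxolan-2-yl)-2,3-dimethoxyphenoxy]-4-methoxybenzoic acid F5. Esterification with MeI and K2CO3 in DMF rejoins the route at 23.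

3. Step 13. Reduction of the hindered ester, deactivated by the para aluminium phenoxide, may stall, or the p-hydroxybenzyl aluminium alkoxides may lose oxygen through quinone methides and be over-reduced to methyl groups. The fallback brings C1 to the aldehyde level before deprotection and sets out from 23: i-Bu2AlH (CH2Cl2, −78 °C) gives {2-bromo-3-[6-(1,3-dioxolan-2-yl)-2,3-dimethoxyphenoxy]-4-methoxyphenyl}methanol F6, and MnO2 (CH2Cl2, rt) gives 2-bromo-3-[6-(1,3-dioxolan-2-yl)-2,3-dimethoxyphenoxy]-4-methoxybenzaldehyde F7. BBr3 (CH2Cl2, −78 → 0 °C, then H2O) gives 2-bromo-3-(6-formyl-2,3-dihydroxyphenoxy)-4-hydroxybenzaldehyde F8, and Br2 in AcOH gives 2,5-dibromo-3-(4-bromo-6-formyl-2,3-dihydroxyphenoxy)-4-hydroxybenzaldehyde F9. NaBH4 in MeOH at 0 °C then reduces both aldehydes in the presence of the free phenols and arrives directly at 26.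

**Further compounds**

F1 | step 8 | methyl (2E,3E)-4-[6-(1,3-dioxolan-2-yl)-2,3-dimethoxyphenoxy]-2-[2-(ethoxycarbonyloxy)ethylidene]but-3-enoate | CCOC(=O)OC/C=C(\C=C\Oc1c(C2OCCO2)ccc(OC)c1OC)C(=O)OC
F2 | step 8 | methyl (2E,3E)-4-[6-(1,3-dioxolan-2-yl)-2,3-dimethoxyphenoxy]-2-(3-ethoxy-3-oxopropylidene)but-3-enoate | CCOC(=O)C/C=C(\C=C\Oc1c(C2OCCO2)ccc(OC)c1OC)C(=O)OC
F3 | step 8 | (3E,5E)-6-[6-(1,3-dioxolan-2-yl)-2,3-dimethoxyphenoxy]-4-(methoxycarbonyl)hexa-3,5-dienoic acid | OC(=O)C/C=C(\C=C\Oc1c(C2OCCO2)ccc(OC)c1OC)C(=O)OC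
F4 | step 10 | 3-[6-(1,3-dioxolan-2-yl)-2,3-dimethoxyphenoxy]-4-methoxybenzoic acid | OC(=O)c1ccc(OC)c(Oc2c(C3OCCO3)ccc(OC)c2OC)c1
F5 | step 10 | 2-bromo-3-[6-(1,3-dioxolan-2-yl)-2,3-dimethoxyphenoxy]-4-methoxybenzoic acid | OC(=O)c1ccc(OC)c(Oc2c(C3OCCO3)ccc(OC)c2OC)c1Br
F6 | step 13 | {2-bromo-3-[6-(1,3-dioxolan-2-yl)-2,3-dimethoxyphenoxy]-4-methoxyphenyl}methanol | OCc1ccc(OC)c(Oc2c(C3OCCO3)ccc(OC)c2OC)c1Br
F7 | step 13 | 2-bromo-3-[6-(1,3-dioxolan-2-yl)-2,3-dimethoxyphenoxy]-4-methoxybenzaldehyde | O=Cc1ccc(OC)c(Oc2c(C3OCCO3)ccc(OC)c2OC)c1Br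
F8 | step 13 | 2-bromo-3-(6-formyl-2,3-dihydroxyphenoxy)-4-hydroxybenzaldehyde | O=Cc1ccc(O)c(Oc2c(C=O)ccc(O)c2O)c1Br
F9 | step 13 | 2,5-dibromo-3-(4-bromo-6-formyl-2,3-dihydroxyphenoxy)-4-hydroxybenzaldehyde | O=Cc1cc(Br)c(O)c(Oc2c(C=O)cc(Br)c(O)c2O)c1Br
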